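**Assumption:** the SMILES is read as (2S,4S,6S)-4-bromo-1-[(Z)-2-bromoethylidene]-2,6-dichloro-3,3-dimethylcyclohexane (the two chlorines cis to each other, bromine trans to both, CH2Br on the C2 side); compounds 1, 3 and 8 are bought.

## Retrosynthetic overview

1. Target 14 ⇐ diene 11 by a 1,4-bromochlorination across the s-trans 1-vinylcyclohexene: this sets C1'–Br, the C6–Cl centre and the Z alkene in one step.
2. Diene 11 ⇐ bicyclo[3.1.0]hexyl vinyl carbinol 9 by a cyclopropylcarbinyl-to-homoallyl ring expansion with bromide (five- to six-membered ring, sets the neopentyl C–Br centre).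
3. Carbinol 9 ⇐ chloro ketone 7 + vinylmagnesium bromide 8; 7 ⇐ ketone 5 by α-chlorination anti to the cyclopropane.
4. Ketone 5 ⇐ 4,4-dimethylcyclopent-2-en-1-one 1 by enantioselective reduction, hydroxyl-directed cyclopropanation with 3, and oxidation.
5. Ring order: cyclopentene (bought) → cyclopropane fused onto it → cyclohexene by ring expansion.

## Route

Step 1
Reactants: 1 4,4-dimethylcyclopent-2-en-1-one
Product: 2 (S)-4,4-dimethylcyclopent-2-en-1-ol
Conditions: (R)-Me-CBS oxazaborolidine [(R)-1-methyl-3,3-diphenyltetrahydro-1H,3H-pyrrolo[1,2-c][1,3,2]oxazaborole] (10 mol %), catecholborane, toluene, −78 °C; aq NaOH work-up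
Reagents that add atoms: none
Why: Corey–Bakshi–Shibata reduction, in which the oxazaborolidine binds the carbonyl with the alkenyl arm as the large group and delivers hydride to one face to give the S carbinol, whose only task is to steer step 2.

Step 2
Reactants: 2 (S)-4,4-dimethylcyclopent-2-en-1-ol; 3 diiodomethane
Product: 4 (1R,2S,5S)-4,4-dimethylbicyclo[3.1.0]hexan-2-ol
Conditions: Et2Zn, CH2I2, CH2Cl2, 0 °C
Reagents that add atoms: none
Why: Hydroxyl-directed Simmons–Smith (Furukawa) cyclopropanation, in which the zinc alkoxide delivers CH2 to the alkene face syn to oxygen, so the carbinol centre fixes both ring-fusion centres.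

Step 3
Reactants: 4 (1R,2S,5S)-4,4-dimethylbicyclo[3.1.0]hexan-2-ol
Product: 5 (1R,5S)-4,4-dimethylbicyclo[3.1.0]hexan-2-one
Conditions: Dess–Martin periodinane (1,1,1-triacetoxy-1,1-dihydro-1,2-benziodoxol-3(1H)-one), CH2Cl2, 0 °C to rt
Reagents that add atoms: none
Why: Dess–Martin oxidation of a secondary alcohol under near-neutral conditions leaves the cyclopropane untouched and removes the carbinol centre that is no longer needed.

Step 4
Reactants: 5 (1R,5S)-4,4-dimethylbicyclo[3.1.0]hexan-2-one
Product: 7 (1R,3R,5S)-3-chloro-4,4-dimethylbicyclo[3.1.0]hexan-2-one, via lithium enolate 6 (not isolated)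
Conditions: LiN(i-Pr)2, THF, −78 °C; then p-TsCl, −78 °C
Reagents that add atoms: p-toluenesulfonyl chloride, Cc1ccc(cc1)S(=O)(=O)Cl
Why: Enolate chlorination with the sulfonyl chloride as Cl+ donor, in which only C3 can enolise (C1 is a cyclopropane bridgehead) and the electrophile enters the convex face anti to the cyclopropane methylene, setting C3 (R).

Step 5
Reactants: 7 (1R,3R,5S)-3-chloro-4,4-dimethylbicyclo[3.1.0]hexan-2-one; 8 vinylmagnesium bromide
Product: 9 (1R,2S,3R,5S)-3-chloro-2-ethenyl-4,4-dimethylbicyclo[3.1.0]hexan-2-ol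
Conditions: CH2=CHMgBr, CeCl3, THF, −78 °C; aq NH4Cl
Reagents that add atoms: none
Why: Organocerium 1,2-addition, in which the weakly basic vinylcerium reagent adds to the α-chloro ketone faster than it enolises it, so C3 is not epimerised; the new carbinol centre (drawn for attack anti to chlorine) is destroyed in step 6, so either epimer serves.

Step 6
Reactants: 9 (1R,2S,3R,5S)-3-chloro-2-ethenyl-4,4-dimethylbicyclo[3.1.0]hexan-2-ol
Product: 11 (4S,6S)-4-bromo-6-chloro-1-ethenyl-5,5-dimethylcyclohex-1-ene, via cyclopropylcarbinyl-allyl cation 10 (not isolated)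
Conditions: 48% aq HBr, pentane, 0 °C, 15 min, vigorous stirring
Reagents that add atoms: hydrogen bromide, Br
Why: Julia-type cyclopropylcarbinyl-to-homoallyl rearrangement (as in the i-steroid series), in which ionisation gives the vinyl- and cyclopropyl-stabilised cation 10 and bromide opens the ring-fusion bond at the more substituted cyclopropane carbon with inversion, which expands the five-membered ring to the cyclohexene and sets C4–Br (S) trans to chlorine.

Step 7
Reactants: 11 (4S,6S)-4-bromo-6-chloro-1-ethenyl-5,5-dimethylcyclohex-1-ene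
Product: 14 (2S,4S,6S)-4-bromo-1-[(Z)-2-bromoethylidene]-2,6-dichloro-3,3-dimethylcyclohexane, via bromoallyl cation 12 (not isolated), via alkoxymethyleneiminium salt 13 (not isolated)
Conditions: N-bromosuccinimide (1.05 equiv), DMF (10 equiv), CH2Cl2, −60 °C, 1 h; then Me3SiCl (1.5 equiv), −60 to −20 °C
Reagents that add atoms: N-bromosuccinimide, O=C1CCC(=O)N1Br; chlorotrimethylsilane, C[Si](C)(C)Cl
Why: Proposed new method: a formamide-relayed 1,4-bromochlorination of a 1,3-diene, in which Br+ adds to the open terminal CH2 of the s-trans diene (cation 12 carries no charge on the carbon next to C–Cl and keeps CH2Br syn to the CHCl carbon, which fixes the Z alkene), DMF oxygen traps ring carbon C2 on the face away from the pseudoaxial C–Cl bond to give 13, and chloride set free when Me3SiCl silylates the succinimide anion displaces DMF by SN2 with inversion, so the new chlorine ends cis to the old one and trans to bromine, where direct chloride capture of the cation would be expected to give the trans epimer; the closest known reaction types are the N-bromosuccinimide/DMF bromoformyloxylation of alkenes and the Vilsmeier-type conversion of alcohols into chlorides with inversion.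

## Compound list

1 | 4,4-dimethylcyclopent-2-en-1-one | O=C1C=CC(C)(C)C1 | starting material
2 | (S)-4,4-dimethylcyclopent-2-en-1-ol | O[C@@H]1C=CC(C)(C)C1 | intermediate
3 | diiodomethane | ICI | starting material
4 | (1R,2S,5S)-4,4-dimethylbicyclo[3.1.0]hexan-2-ol (OH cis to the cyclopropane) | O[C@H]1CC(C)(C)[C@H]2C[C@@H]12 | intermediate
5 | (1R,5S)-4,4-dimethylbicyclo[3.1.0]hexan-2-one | O=C1CC(C)(C)[C@H]2C[C@@H]12 | intermediate
6 | lithium (1R,5S)-4,4-dimethylbicyclo[3.1.0]hex-2-en-2-olate | [Li+].[O-]C1=CC(C)(C)[C@H]2C[C@@H]12 | intermediate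
7 | (1R,3R,5S)-3-chloro-4,4-dimethylbicyclo[3.1.0]hexan-2-one (Cl trans to the cyclopropane) | O=C1[C@H](Cl)C(C)(C)[C@H]2C[C@@H]12 | intermediate
8 | vinylmagnesium bromide | C=C[Mg]Br | starting material
9 | (1R,2S,3R,5S)-3-chloro-2-ethenyl-4,4-dimethylbicyclo[3.1.0]hexan-2-ol | C=C[C@@]1(O)[C@H](Cl)C(C)(C)[C@H]2C[C@@H]12 | intermediate
10 | 3-chloro-2-ethenyl-4,4-dimethylbicyclo[3.1.0]hexan-2-ylium (C2 cation of 9; ring-fusion and C–Cl centres as in 9) | C=C[C+]1[C@H](Cl)C(C)(C)[C@H]2C[C@@H]12 | intermediate
11 | (4S,6S)-4-bromo-6-chloro-1-ethenyl-5,5-dimethylcyclohex-1-ene (Br trans to Cl) | C=CC1=CC[C@H](Br)C(C)(C)[C@H]1Cl | intermediate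
12 | (3S,5S)-5-bromo-2-[(Z)-2-bromoethylidene]-3-chloro-4,4-dimethylcyclohexan-1-ylium (allyl cation, one resonance form) | CC1(C)[C@@H](Br)C[CH+]/C(=C/CBr)[C@@H]1Cl | intermediate
13 | {[(1R,2Z,3S,5S)-5-bromo-2-(2-bromoethylidene)-3-chloro-4,4-dimethylcyclohexyl]oxy}-N,N-dimethylmethaniminium succinimidate (O trans to the C3 chlorine) | CC1(C)[C@@H](Br)C[C@@H](OC=[N+](C)C)/C(=C/CBr)[C@@H]1Cl.O=C1CCC(=O)[N-]1 | intermediate
14 | (2S,4S,6S)-4-bromo-1-[(Z)-2-bromoethylidene]-2,6-dichloro-3,3-dimethylcyclohexane | CC1(C)[C@@H](Br)C[C@H](Cl)/C(=C/CBr)[C@@H]1Cl | target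

## Step count and risks

Total steps: 7. Longest linear sequence: 7.

The three steps most likely to fail:

**Step 7 (the proposed new method).** Direct chloride capture of cation 12, chloride attack at the exocyclic allyl terminus, or SN1 collapse of 13 would give the C6 epimer or the 1,2-adduct. The fallback uses known chemistry and sets out from 11. A Pd(OAc)2-catalysed 1,4-dichlorination (LiCl, p-benzoquinone, AcOH, rt) adds chloride to the terminal carbon and then to the π-allylpalladium intermediate anti to the metal, which sits on the face away from the C–Cl bond. This gives (2S,4S,6S)-4-bromo-2,6-dichloro-1-[(Z)-2-chloroethylidene]-3,3-dimethylcyclohexane F6. Finkelstein exchange of the primary allylic chloride alone (LiBr, acetone) then comes back to the route at 14.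

**Step 6 (ring expansion).** Bromide may instead be taken up at the allyl terminus or at the cyclopropane CH2 (attack at the ring-fusion carbon is neopentyl-like), and HBr can add to the diene product. The fallback sets out from 7 and removes the allylic terminus. Ethynylmagnesium bromide (HC≡CMgBr) with CeCl3 gives (1R,2R,3R,5S)-3-chloro-2-ethynyl-4,4-dimethylbicyclo[3.1.0]hexan-2-ol F4. Its propargylic cation leans harder on the cyclopropane and has no allylic terminus, and the same HBr opening (the known Julia route to enynyl bromides) gives (4S,6S)-4-bromo-6-chloro-1-ethynyl-5,5-dimethylcyclohex-1-ene F5. Semi-hydrogenation over Pd/CaCO3 poisoned with Pb(OAc)2 and quinoline comes back to the route at 11.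

**Step 4 (chlorination).** The electrophile may enter on the cyclopropane face, the ratio may be low, or dichlorination may occur. The fallback sets out from 5 and uses oxygenation followed by inversion, so it gives the right epimer if electrophiles prefer the cyclopropane face. LiN(i-Pr)2 and Me3SiCl give (1R,5S)-4,4-dimethyl-2-(trimethylsilyloxy)bicyclo[3.1.0]hex-2-ene F1. Rubottom oxidation with m-CPBA gives (1R,3S,5S)-3-hydroxy-4,4-dimethylbicyclo[3.1.0]hexan-2-one F2. Tf2O and pyridine give (1R,3S,5S)-4,4-dimethyl-2-oxobicyclo[3.1.0]hexan-3-yl trifluoromethanesulfonate F3. LiCl in DMF then displaces the triflate with inversion and comes back to the route at 7.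

## Further compounds

F1 | step 4 | (1R,5S)-4,4-dimethyl-2-(trimethylsilyloxy)bicyclo[3.1.0]hex-2-ene | C[Si](C)(C)OC1=CC(C)(C)[C@H]2C[C@@H]12
F2 | step 4 | (1R,3S,5S)-3-hydroxy-4,4-dimethylbicyclo[3.1.0]hexan-2-one | O=C1[C@@H](O)C(C)(C)[C@H]2C[C@@H]12
F3 | step 4 | (1R,3S,5S)-4,4-dimethyl-2-oxobicyclo[3.1.0]hexan-3-yl trifluoromethanesulfonate | O=C1[C@@H](OS(=O)(=O)C(F)(F)F)C(C)(C)[C@H]2C[C@@H]12
F4 | step 6 | (1R,2R,3R,5S)-3-chloro-2-ethynyl-4,4-dimethylbicyclo[3.1.0]hexan-2-ol | C#C[C@@]1(O)[C@H](Cl)C(C)(C)[C@H]2C[C@@H]12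
F5 | step 6 | (4S,6S)-4-bromo-6-chloro-1-ethynyl-5,5-dimethylcyclohex-1-ene | C#CC1=CC[C@H](Br)C(C)(C)[C@H]1Cl
F6 | step 7 | (2S,4S,6S)-4-bromo-2,6-dichloro-1-[(Z)-2-chloroethylidene]-3,3-dimethylcyclohexane | CC1(C)[C@@H](Br)C[C@H](Cl)/C(=C/CCl)[C@@H]1Cl
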